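**Assumptions.**
- The catalyst-to-product sense of the enal epoxidation is taken from the usual iminium face model: the (R)-diarylprolinol ether gives the (2R,3S)-epoxy aldehyde. If optical rotation shows the opposite sense, use the (S)-catalyst.
- The target stereochemistry is read as flavanone C2 = S and benzodioxane carbons = (R,R), trans.
- In protocatechualdehyde the 4-OH (para to CHO) is the more acidic phenol.

## Retrosynthetic overview
1. Silandrin comes from global debenzylation of benzyl-protected flavanone 11. The flavanone ring is the last ring formed, by a catalyst-controlled oxa-Michael cyclisation of chalcone 10.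
2. Chalcone 10 comes from a Claisen–Schmidt condensation of the benzodioxane aldehyde 8 with phloroacetophenone 9.
3. The trans-benzodioxane 8 (second ring) comes from Mitsunobu closure of 7. Compound 7 comes from C3-selective opening of trans-epoxide 5 by protocatechualdehyde 6. Two inversions give net syn O,O-delivery across the E-alkene, so the ring is trans.
4. Epoxide 5 (first ring) comes from a diarylprolinol-catalysed epoxidation of O-benzylconiferaldehyde 2 with H2O2, followed by reduction and benzylation. This sets both epoxide stereocentres.

## Route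

**Step 1**
Reactants: 1 (coniferaldehyde, (E)-4-hydroxy-3-methoxycinnamaldehyde)
Product: 2 ((E)-4-benzyloxy-3-methoxycinnamaldehyde)
Conditions: BnBr, K2CO3, DMF, rt, 12 h
Reagents that add atoms: benzyl bromide, BrCc1ccccc1
Why: Williamson O-benzylation of the phenol masks it, so the enal can form a clean iminium in Step 2 and the phenol survives until the final hydrogenolysis.

**Step 2 (one pot, two stages; epoxy aldehyde 3 is not isolated)**
Reactants: 2
Product: 4 ((2S,3S)-3-(4-benzyloxy-3-methoxyphenyl)oxiran-2-yl-methanol), via 3 ((2R,3S)-3-(4-benzyloxy-3-methoxyphenyl)oxirane-2-carbaldehyde)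
Conditions: (i) (R)-diphenylprolinol TMS ether (10 mol%), 35% aq. H2O2 (1.5 equiv), CH2Cl2, rt, 3 h; (ii) add EtOH, NaBH4, 0 °C, 30 min
Reagents that add atoms: hydrogen peroxide, OO (NaBH4 adds only H)
Why: Iminium-catalysed nucleophilic epoxidation of an enal (Jørgensen–Hayashi type). The catalyst blocks one face of the E-iminium, so HOO⁻ adds to one face of Cβ. The enamine then closes onto the peroxide O to give the trans-epoxide, which sets C2 and C3, and NaBH4 reduces the aldehyde to the alcohol.

**Step 3**
Reactants: 4
Product: 5 ((2S,3S)-2-(benzyloxymethyl)-3-(4-benzyloxy-3-methoxyphenyl)oxirane)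
Conditions: NaH (1.2 equiv), BnBr (1.2 equiv), TBAI (5 mol%), THF, 0 °C to rt, 4 h
Reagents that add atoms: benzyl bromide, BrCc1ccccc1
Why: Williamson benzylation of the primary alkoxide. It removes the free hydroxyl so that Payne rearrangement cannot divert the phenoxide opening in Step 4, and the benzyl group is removed in the last step with no extra operation.

**Step 4**
Reactants: 5; 6 (3,4-dihydroxybenzaldehyde)
Product: 7 ((R)-Ca, (S)-Cb open-chain ether: 4-[(R)-(4-benzyloxy-3-methoxyphenyl)((S)-1-benzyloxy-2-hydroxypropan-3-yl)]oxy-3-hydroxybenzaldehyde, i.e. ArO–CH(Ar′)–CH(OH)–CH2OBn)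
Conditions: 6 (1.5 equiv), K2CO3 (1.5 equiv), DMF, 90 °C, 24 h
Reagents that add atoms: none
Why: SN2 epoxide opening (Williamson type) by the more acidic 4-phenoxide at the benzylic epoxide carbon C3 with inversion, which sets C3 as R. The 3-OH stays protonated for the next step, and C2 keeps its configuration, with its oxygen now a free secondary alcohol.

**Step 5**
Reactants: 7
Product: 8 ((2R,3R)-trans-2-(4-benzyloxy-3-methoxyphenyl)-3-(benzyloxymethyl)-2,3-dihydrobenzo[1,4]dioxine-6-carbaldehyde)
Conditions: PPh3 (1.5 equiv), DIAD (1.5 equiv), THF (0.03 M), 0 °C to rt, 12 h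
Reagents that add atoms: none (PPh3 and DIAD leave as Ph3P=O and the hydrazide)
Why: Intramolecular Mitsunobu etherification. The only free alcohol, the secondary C2–OH, is activated and displaced by the ortho-phenol in a 6-exo-tet SN2 with inversion, which sets C2 as R. Together with the inversion in Step 4 this gives the trans-2,3-dioxane.

**Step 6**
Reactants: 8; 9 (2′,4′,6′-trihydroxyacetophenone)
Product: 10 ((E)-chalcone: 1-(2,4,6-trihydroxyphenyl)-3-[benzodioxanyl]prop-2-en-1-one carrying the benzyl-protected dioxane)
Conditions: KOH (6 equiv), EtOH/H2O, rt, 48 h; then 1 M HCl, 0 °C, fast extraction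
Reagents that add atoms: none
Why: Claisen–Schmidt aldol condensation. The phenolate form of the chalcone resists cyclisation in base, so the acyclic E-enone is isolated, and the dioxane stereocentres have no acidic C–H and are untouched.

**Step 7**
Reactants: 10
Product: 11 ((2S)-flavanone: 5,7-dihydroxy-2-[dioxanyl]chroman-4-one with benzyl ethers intact)
Conditions: quinine- or quinidine-derived bifunctional squaramide (10 mol%), toluene/CH2Cl2 4:1 (0.02 M), 0 °C, 72 h (use whichever pseudo-enantiomer delivers the (2S)-flavanone)
Reagents that add atoms: none (isomerisation)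
Why: Proposed new method: catalyst-controlled intramolecular oxa-Michael (6-endo-trig) of a fully free 2′,4′,6′-trihydroxychalcone on a B-ring that already carries a remote benzodioxane. The tertiary amine deprotonates the 2′-OH and the squaramide H-bonds the 6′-OH-locked enone carbonyl, so one enone face is attacked and C2 is set. The two dioxane stereocentres are about ten bonds away and should bias nothing, so catalyst control alone sets the diastereomer. The closest known reaction is bifunctional amine–thiourea or amine–squaramide catalysed cyclisation of 2′-hydroxychalcones to flavanones. It is run cold and with a weak amine base to keep retro-oxa-Michael ring opening slow.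

**Step 8**
Reactants: 11
Product: 12 (silandrin)
Conditions: H2 (1 atm), 10% Pd/C, EtOAc/MeOH 1:1, rt, 3 h
Reagents that add atoms: none (H2 adds only hydrogen; toluene is lost)
Why: Catalytic hydrogenolysis removes the phenolic and primary-alcohol benzyl ethers together. The aryl ketone, the flavanone C2 stereocentre and the dioxane ring are untouched under these mild conditions.

## Compound list
1 | coniferaldehyde | COc1cc(/C=C/C=O)ccc1O | starting material
2 | (E)-4-benzyloxy-3-methoxycinnamaldehyde | COc1cc(/C=C/C=O)ccc1OCc1ccccc1 | intermediate
3 | (2R,3S)-epoxy aldehyde | O=C[C@@H]1O[C@H]1c2ccc(OCc3ccccc3)c(OC)c2 | intermediate (not isolated)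
4 | (2S,3S)-epoxy alcohol | OC[C@@H]1O[C@H]1c2ccc(OCc3ccccc3)c(OC)c2 | intermediate
5 | (2S,3S)-epoxy benzyl ether | c1ccccc1COC[C@@H]2O[C@H]2c3ccc(OCc4ccccc4)c(OC)c3 | intermediate
6 | 3,4-dihydroxybenzaldehyde | O=Cc1ccc(O)c(O)c1 | starting material
7 | open-chain aryl ether diol monoether | O=Cc1ccc(O[C@H](c2ccc(OCc3ccccc3)c(OC)c2)[C@@H](O)COCc2ccccc2)c(O)c1 | intermediate
8 | trans-(2R,3R)-benzodioxane aldehyde | COc1cc([C@H]2Oc3ccc(C=O)cc3O[C@@H]2COCc2ccccc2)ccc1OCc1ccccc1 | intermediate
9 | 2′,4′,6′-trihydroxyacetophenone | CC(=O)c1c(O)cc(O)cc1O | starting material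
10 | chalcone | COc1cc([C@H]2Oc3ccc(/C=C/C(=O)c4c(O)cc(O)cc4O)cc3O[C@@H]2COCc2ccccc2)ccc1OCc1ccccc1 | intermediate
11 | (2S)-flavanone, dibenzyl ether | COc1cc([C@H]2Oc3ccc([C@@H]4CC(=O)c5c(O)cc(O)cc5O4)cc3O[C@@H]2COCc2ccccc2)ccc1OCc1ccccc1 | intermediate
12 | silandrin | COc1cc([C@H]2Oc3ccc([C@@H]4CC(=O)c5c(O)cc(O)cc5O4)cc3O[C@@H]2CO)ccc1O | target

**Total steps:** 8 (Step 2 is a one-pot, two-stage operation).
**Longest linear sequence:** 8 (1 → 2 → 4 → 5 → 7 → 8 → 10 → 11 → 12).

## Three steps most likely to fail
1. **Step 7 (proposed new method; enantioselective oxa-Michael).** Risks: modest ee, product racemisation by retro-Michael, and catalyst sequestration by the acidic 4′-OH.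
   Fallback: cyclise chalcone 10 with chalcone isomerase (a known enzymatic cyclisation that gives (2S)-flavanones).
2. **Step 4 (regioselective opening of epoxide 5).** Risks: some C2 attack, and SN1 leakage at the electron-rich benzylic carbon that erodes the stereochemistry at C3.
   Fallback: drop the epoxide route and form the benzodioxane by Ag2O oxidative radical coupling of catechol 6 with O-benzylconiferyl alcohol (a known biomimetic route to trans-benzodioxane neolignans), then separate the enantiomers by chiral HPLC.
3. **Step 5 (Mitsunobu closure).** Risks: elimination, and aryl (phenonium) participation that scrambles C2.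
   Fallback: a stepwise closure. Mesylate the secondary alcohol (MsCl, Et3N), then cyclise with Cs2CO3 in DMF at 60 °C by a preformed-phenoxide SN2, with no phosphonium ion pair.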